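**Retrosynthetic overview**

1. Target 31 ⇐ 30 (PMB off the diosphenol oxygen) ⇐ alkenyl iodide 23 + redox-active ester 28. The C3'–C4' bond of the 2-methylbut-2-enoate is made by a Ni-electrocatalytic decarboxylative alkenylation (α-acyloxymethyl radical from a glycolic-acid carboxyl + (Z)-alkenyl iodide).
2. Enabling feature: C4' is a CH2 bound to the angelate oxygen, so it is available as a stabilised α-acyloxy radical by loss of CO2. C3' is the β-carbon of an enoate whose carbonyl C1'=O can hold nickel on C3' in a five-membered chelate ring (Ni–C3'=C2'–C1'=O) that exists only for the Z isomer. C4' arrives already O-acylated, so no γ-hydroxy enoate and no butenolide ring can form.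
3. 23 ⇐ alcohol 17 + (Z)-3-iodo-2-methylacrylic acid 22 (anti-carbomagnesiation/iodination of propargyl alcohol, then oxidation); 28 ⇐ angelic acid 24 + tert-butyl bromoacetate 25.
4. 17 ⇐ ring B: C7 isopropylidene by aldol/dehydration with acetone, C9 oxygen through the C9,C10-epoxide of the enone opened by PMB alkoxide; ring A: C4 methyl by enol-triflate methylation, C3–OH and C4–H by α-face hydroboration.
5. No ring is closed in the route: both rings of the decalin (ring A C1–C5/C10, ring B C5–C10) and the C5 stereocentre come with (S)-Wieland–Miescher ketone 1.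

Key step: step 18

Remark: eremophilane numbering is used for the decalin (C11 = isopropylidene carbon, C15 = methyl on C4, C14 = methyl on C5, β = face of the C5 methyl) and primed locants C1'–C4' for the 2-methylbut-2-enoate; compounds 1, 18, 24 and 25 are taken as commercially available.

**Route**

Step 1
Reactants: 1 (S)-Wieland–Miescher ketone
Product: 2 (S)-Wieland–Miescher ketone C8-(1,3-dithiolane) (enone carbonyl masked, C4 ketone free, C9=C10 kept)
Conditions: HSCH2CH2SH (1.05 equiv), p-TsOH·H2O (cat.), AcOH, rt
Reagents that add atoms: ethane-1,2-dithiol, SCCS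
Why: Acid-catalysed thioketalisation of this diketone is known to take place selectively at the conjugated carbonyl, which leaves the saturated C4 ketone free and the C5 stereocentre untouched.

Step 2
Reactants: 2 (S)-Wieland–Miescher ketone C8-(1,3-dithiolane)
Product: 4 C4 enol triflate (C3=C4), via potassium enolate 3 (not isolated)
Conditions: KHMDS, THF, −78 °C; PhNTf2, −78 → 0 °C
Reagents that add atoms: N-phenylbis(trifluoromethanesulfonimide), FC(F)(F)S(=O)(=O)N(c1ccccc1)S(=O)(=O)C(F)(F)F
Why: Enol triflate formation (enolisation/O-sulfonylation) can only run toward C3 because C5 is quaternary, and with the enone masked no second enolate competes.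

Step 3
Reactants: 4 C4 enol triflate
Product: 5 4-methyl-3,9-diene C8-dithiolane (4,5-dimethyl, 5R)
Conditions: MeMgBr, Fe(acac)3 (cat.), THF/NMP, −20 → 0 °C
Reagents that add atoms: methylmagnesium bromide, C[Mg]Br
Why: Iron-catalysed Kumada-type cross-coupling of an alkenyl triflate with a methyl Grignard reagent installs C15 on C4 without touching the thioketal or C5.

Step 4
Reactants: 5 4-methyl-3,9-diene C8-dithiolane
Product: 7 (3R,4R,5R)-3α-hydroxy-4β,5β-dimethyl-Δ9 C8-dithiolane, via alkylborane 6 (not isolated)
Conditions: BH3·SMe2 (1.1 equiv), THF, 0 °C → rt; then NaOH (aq), H2O2, 0 °C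
Reagents that add atoms: hydrogen peroxide, OO
Why: Brown hydroboration–oxidation adds H and B syn and anti-Markovnikov to C3=C4 from the α face opposite the angular C5 methyl, which should set 3α-OH (3R) and 4β-CH3 (4R) together, while C9=C10 is shielded by the adjacent spiro-dithiolane and the quaternary C5.

Step 5
Reactants: 7 (3R,4R,5R)-3α-hydroxy-4β,5β-dimethyl-Δ9 C8-dithiolane
Product: 8 TBS ether of 7
Conditions: TBSCl, imidazole, DMF, rt
Reagents that add atoms: tert-butyldimethylsilyl chloride, CC(C)(C)[Si](C)(C)Cl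
Why: Standard silylation of a secondary alcohol protects C3–OH against the later base, enolate and mesylation steps without affecting any stereocentre.

Step 6
Reactants: 8 TBS ether of 7
Product: 9 (4aR,5R,6R)-6-[(tert-butyldimethylsilyl)oxy]-4a,5-dimethyl-4,4a,5,6,7,8-hexahydronaphthalen-2(3H)-one (C8 enone)
Conditions: MeI (excess), CaCO3, MeCN/H2O (4:1), 50 °C
Reagents that add atoms: water, O
Why: Alkylative hydrolysis of the dithiolane (S-methylation, hydrolysis of the allylic thionium ion) should return the conjugated enone under buffered conditions that leave the silyl ether intact.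

Step 7
Reactants: 9 C8 enone
Product: 10 9,10-epoxy-8-ketone (epoxide face not controlled)
Conditions: 30% H2O2, NaOH (aq), MeOH, 0 °C → rt
Reagents that add atoms: hydrogen peroxide, OO
Why: Weitz–Scheffer nucleophilic epoxidation of the β,β-disubstituted enone has direct analogy in steroidal 4-en-3-ones, and both new epoxide centres are destroyed in step 8 so facial selectivity is irrelevant.

Step 8
Reactants: 10 9,10-epoxy-8-ketone
Product: 12 9-[(4-methoxybenzyl)oxy] enone (PMB-protected diosphenol), via hydroxy ether 11 (not isolated)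
Conditions: 4-methoxybenzyl alcohol (5 equiv), NaH (0.3 equiv), THF, 60 °C
Reagents that add atoms: 4-methoxybenzyl alcohol, COc1ccc(CO)cc1
Why: Alkoxide opening of an α,β-epoxy ketone at the α-carbon C9 followed by E1cB loss of the C10 hydroxyl is the known route to 2-alkoxy enones and should deliver the diosphenol already protected.

Step 9
Reactants: 12 9-[(4-methoxybenzyl)oxy] enone
Product: 14 C7 aldol adduct with a 2-hydroxypropan-2-yl group (C7 epimers), via lithium enolate 13 (not isolated)
Conditions: LDA, THF, −78 °C; acetone, −78 °C; AcOH quench at −78 °C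
Reagents that add atoms: acetone, CC(C)=O
Why: Kinetic α'-deprotonation at C7 and aldol addition to acetone bring in C11–C13, and the new C7 stereocentre is removed in step 10.

Step 10
Reactants: 14 C7 aldol adduct
Product: 16 C7-isopropylidene dienone (TBS and PMB in place), via tertiary mesylate 15 (not isolated)
Conditions: MsCl, Et3N, CH2Cl2, 0 °C → rt; then DBU, rt
Reagents that add atoms: none
Why: Mesylation and E1cB elimination through the acidic C7–H should give the conjugated tetrasubstituted C7=C11 alkene in preference to the isopropenyl isomer.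

Step 11
Reactants: 16 C7-isopropylidene dienone
Product: 17 (4aR,5R,6R)-6-hydroxy-1-[(4-methoxybenzyl)oxy]-4a,5-dimethyl-3-(propan-2-ylidene)-4,4a,5,6,7,8-hexahydronaphthalen-2(3H)-one
Conditions: HF·pyridine, pyridine/THF, 0 °C → rt
Reagents that add atoms: none
Why: Fluoride-mediated desilylation frees only C3–OH, since the PMB enol ether and the dienone are stable to buffered HF.

Step 12
Reactants: 18 prop-2-yn-1-ol
Product: 20 (Z)-3-iodo-2-methylprop-2-en-1-ol, via alkenylmagnesium chelate 19 (not isolated)
Conditions: MeMgBr (2.5 equiv), CuI (10 mol%), THF, −10 °C → rt; then I2, −10 °C; aq. HCl work-up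
Reagents that add atoms: methylmagnesium bromide, C[Mg]Br; iodine, II
Why: Copper-catalysed anti-carbomagnesiation of the propargylic alkoxide places methyl on C2 and magnesium on C3 cis to CH2O in a five-membered chelate, and iodinolysis with retention fixes the Z geometry.

Step 13
Reactants: 20 (Z)-3-iodo-2-methylprop-2-en-1-ol
Product: 22 (Z)-3-iodo-2-methylprop-2-enoic acid, via iodo enal 21 (not isolated)
Conditions: TEMPO (cat.), NaOCl (cat.), NaClO2, MeCN/phosphate buffer (pH 6.7), 35 °C
Reagents that add atoms: sodium chlorite, [Na+].[O-]Cl=O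
Why: TEMPO/hypochlorite-catalysed chlorite oxidation takes the allylic alcohol through the aldehyde to the acid in one flask under near-neutral conditions, so the sensitive Z-β-iodo enal is consumed as it forms.

Step 14
Reactants: 17 C3 alcohol; 22 (Z)-3-iodo-2-methylprop-2-enoic acid
Product: 23 (3R,4R,5R)-9-[(4-methoxybenzyl)oxy]-8-oxoeremophila-7(11),9-dien-3-yl (2Z)-3-iodo-2-methylprop-2-enoate
Conditions: DIC, DMAP (0.2 equiv), CH2Cl2, 0 °C → rt
Reagents that add atoms: none
Why: Steglich esterification acylates the equatorial C3–OH with retention at C3, and the α-methyl group of the acid disfavours addition–elimination of the catalyst at C3' so the Z geometry should be kept.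

Step 15
Reactants: 24 angelic acid; 25 tert-butyl bromoacetate
Product: 26 tert-butyl 2-{[(2Z)-2-methylbut-2-enoyl]oxy}acetate
Conditions: Cs2CO3, DMF, rt
Reagents that add atoms: none
Why: Carboxylate O-alkylation (SN2) forms the angelate ester without acyl activation and therefore without angelate-to-tiglate isomerisation.

Step 16
Reactants: 26 tert-butyl 2-{[(2Z)-2-methylbut-2-enoyl]oxy}acetate
Product: 27 2-{[(2Z)-2-methylbut-2-enoyl]oxy}acetic acid
Conditions: TFA, CH2Cl2, 0 °C → rt
Reagents that add atoms: none
Why: Acidolysis of the tert-butyl ester (loss of isobutene) frees the carboxylic acid while the angelate ester is stable to TFA at room temperature.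

Step 17
Reactants: 27 2-{[(2Z)-2-methylbut-2-enoyl]oxy}acetic acid
Product: 28 1,3-dioxoisoindolin-2-yl 2-{[(2Z)-2-methylbut-2-enoyl]oxy}acetate (redox-active ester)
Conditions: N-hydroxyphthalimide, DIC, DMAP (cat.), CH2Cl2, rt
Reagents that add atoms: N-hydroxyphthalimide, O=C1N(O)C(=O)c2ccccc12
Why: Carbodiimide coupling with N-hydroxyphthalimide is the standard preparation of redox-active esters and does not touch the angelate.

Step 18
Reactants: 23 alkenyl iodide; 28 redox-active ester (2.5 equiv)
Product: 30 PMB-protected target diester, via acyloxymethyl radical 29 (not isolated)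
Conditions: NiCl2·6H2O (20 mol%), 2,2'-bipyridine (20 mol%), AgNO3 (0.3 equiv), DMF, Mg anode/RVC cathode, undivided cell, constant current, rt
Reagents that add atoms: none
Why: Cathodically generated low-valent Ni(bpy) inserts into the C3'–I bond of 23 with retention, while single-electron reduction of 28 (at the silver-coated cathode or by Ni(I)) expels phthalimide anion and CO2 to give radical 29, which is captured by the alkenylnickel(II) species and reductively eliminated from Ni(III) to form the C3'–C4' bond, the Mg anode supplying the electrons. The closest known reaction type is the Ni-electrocatalytic decarboxylative alkenylation of N-hydroxyphthalimide esters with alkenyl halides, which has been used with α-oxygenated alkyl radicals and with β-halo enoates. No ring is closed and no stereocentre is created; the one stereochemical demand is retention of the Z geometry, secured by stereoretentive oxidative addition and reductive elimination at the sp2 carbon and by the C1'=O chelate to nickel on C3' that only the Z form allows. Chemoselectivity is needed against the cross-conjugated dienone, the two enoates and the allylic C4'–O bond of the product: the C–I bond and the redox-active ester are reduced at much less negative potential, the ester is used in excess so that it remains the electron sink, and the acidic, chelating diosphenol is masked as its PMB ether. Because C4' arrives O-acylated, the free (Z)-γ-hydroxy enoate that would lactonise with loss of the terpenol never exists.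

Step 19
Reactants: 30 PMB-protected target diester
Product: 31 target, (3R,4R,5R)-9-hydroxy-8-oxoeremophila-7(11),9-dien-3-yl (2Z)-2-methyl-4-{[(2Z)-2-methylbut-2-enoyl]oxy}but-2-enoate
Conditions: TFA, anisole, CH2Cl2, 0 °C
Reagents that add atoms: none
Why: Acidolytic cleavage of the PMB enol ether (benzylic SN1, cation trapped by anisole) should free the diosphenol without affecting the esters, the Z alkenes or the stereocentres.

**Compound list**

1 | (S)-Wieland–Miescher ketone, (8aS)-8a-methyl-3,4,8,8a-tetrahydronaphthalene-1,6(2H,7H)-dione | O=C1CCCC2=CC(=O)CC[C@]12C | starting material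
2 | (S)-Wieland–Miescher ketone C8-(1,3-dithiolane), C4 ketone free, 5S | O=C1CCCC2=CC3(SCCS3)CC[C@]12C | intermediate
3 | potassium enolate of 2 (C3=C4, O− on C4) | [K+].[O-]C1=CCCC2=CC3(SCCS3)CC[C@]12C | intermediate
4 | C4 enol triflate of 2 (C3=C4, 5S) | FC(F)(F)S(=O)(=O)OC1=CCCC2=CC3(SCCS3)CC[C@]12C | intermediate
5 | 4,5-dimethyl-3,9-diene C8-dithiolane (5R) | CC1=CCCC2=CC3(SCCS3)CC[C@]12C | intermediate
6 | 3α-boryl-4β-methyl alkylborane, drawn as RBH2 | B[C@@H]1CCC2=CC3(SCCS3)CC[C@]2(C)[C@H]1C | intermediate
7 | (3R,4R,5R)-3α-hydroxy-4β,5β-dimethyl-Δ9 C8-dithiolane | O[C@@H]1CCC2=CC3(SCCS3)CC[C@]2(C)[C@H]1C | intermediate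
8 | TBS ether of 7 | CC(C)(C)[Si](C)(C)O[C@@H]1CCC2=CC3(SCCS3)CC[C@]2(C)[C@H]1C | intermediate
9 | (4aR,5R,6R)-6-[(tert-butyldimethylsilyl)oxy]-4a,5-dimethyl-4,4a,5,6,7,8-hexahydronaphthalen-2(3H)-one | CC(C)(C)[Si](C)(C)O[C@@H]1CCC2=CC(=O)CC[C@]2(C)[C@H]1C | intermediate
10 | 9,10-epoxide of 9 (epoxide configuration unspecified) | CC(C)(C)[Si](C)(C)O[C@@H]1CCC2(O3)C3C(=O)CC[C@]2(C)[C@H]1C | intermediate
11 | 10-hydroxy-9-[(4-methoxybenzyl)oxy]-8-ketone (C9, C10 unspecified) | CC(C)(C)[Si](C)(C)O[C@@H]1CCC2(O)C(OCc3ccc(OC)cc3)C(=O)CC[C@]2(C)[C@H]1C | intermediate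
12 | (4aR,5R,6R)-6-[(tert-butyldimethylsilyl)oxy]-1-[(4-methoxybenzyl)oxy]-4a,5-dimethyl-4,4a,5,6,7,8-hexahydronaphthalen-2(3H)-one | CC(C)(C)[Si](C)(C)O[C@@H]1CCC2=C(OCc3ccc(OC)cc3)C(=O)CC[C@]2(C)[C@H]1C | intermediate
13 | lithium C7 enolate of 12 | [Li+].CC(C)(C)[Si](C)(C)O[C@@H]1CCC2=C(OCc3ccc(OC)cc3)C([O-])=CC[C@]2(C)[C@H]1C | intermediate
14 | C7 aldol adduct of 12 with acetone, 7-(2-hydroxypropan-2-yl), C7 epimers | CC(C)(C)[Si](C)(C)O[C@@H]1CCC2=C(OCc3ccc(OC)cc3)C(=O)C(C(C)(C)O)C[C@]2(C)[C@H]1C | intermediate
15 | tertiary mesylate of 14 | CC(C)(C)[Si](C)(C)O[C@@H]1CCC2=C(OCc3ccc(OC)cc3)C(=O)C(C(C)(C)OS(C)(=O)=O)C[C@]2(C)[C@H]1C | intermediate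
16 | (4aR,5R,6R)-6-[(tert-butyldimethylsilyl)oxy]-1-[(4-methoxybenzyl)oxy]-4a,5-dimethyl-3-(propan-2-ylidene)-4,4a,5,6,7,8-hexahydronaphthalen-2(3H)-one | CC(C)(C)[Si](C)(C)O[C@@H]1CCC2=C(OCc3ccc(OC)cc3)C(=O)C(=C(C)C)C[C@]2(C)[C@H]1C | intermediate
17 | (4aR,5R,6R)-6-hydroxy-1-[(4-methoxybenzyl)oxy]-4a,5-dimethyl-3-(propan-2-ylidene)-4,4a,5,6,7,8-hexahydronaphthalen-2(3H)-one | O[C@@H]1CCC2=C(OCc3ccc(OC)cc3)C(=O)C(=C(C)C)C[C@]2(C)[C@H]1C | intermediate
18 | prop-2-yn-1-ol | C#CCO | starting material
19 | chelated (Z)-alkenylmagnesium bromide magnesium alkoxide | Br[Mg]/C=C(/C)CO[Mg]Br | intermediate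
20 | (Z)-3-iodo-2-methylprop-2-en-1-ol | I/C=C(/C)CO | intermediate
21 | (Z)-3-iodo-2-methylprop-2-enal | I/C=C(/C)C=O | intermediate
22 | (Z)-3-iodo-2-methylprop-2-enoic acid | I/C=C(/C)C(=O)O | intermediate
23 | (3R,4R,5R)-9-[(4-methoxybenzyl)oxy]-8-oxoeremophila-7(11),9-dien-3-yl (2Z)-3-iodo-2-methylprop-2-enoate | I/C=C(/C)C(=O)O[C@@H]1CCC2=C(OCc3ccc(OC)cc3)C(=O)C(=C(C)C)C[C@]2(C)[C@H]1C | intermediate
24 | angelic acid, (2Z)-2-methylbut-2-enoic acid | C/C=C(/C)C(=O)O | starting material
25 | tert-butyl bromoacetate | BrCC(=O)OC(C)(C)C | starting material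
26 | tert-butyl 2-{[(2Z)-2-methylbut-2-enoyl]oxy}acetate | C/C=C(/C)C(=O)OCC(=O)OC(C)(C)C | intermediate
27 | 2-{[(2Z)-2-methylbut-2-enoyl]oxy}acetic acid | C/C=C(/C)C(=O)OCC(=O)O | intermediate
28 | 1,3-dioxoisoindolin-2-yl 2-{[(2Z)-2-methylbut-2-enoyl]oxy}acetate | C/C=C(/C)C(=O)OCC(=O)ON1C(=O)c2ccccc2C1=O | intermediate
29 | {[(2Z)-2-methylbut-2-enoyl]oxy}methyl radical | C/C=C(/C)C(=O)O[CH2] | intermediate
30 | (3R,4R,5R)-9-[(4-methoxybenzyl)oxy]-8-oxoeremophila-7(11),9-dien-3-yl (2Z)-2-methyl-4-{[(2Z)-2-methylbut-2-enoyl]oxy}but-2-enoate | C/C=C(/C)C(=O)OC/C=C(/C)C(=O)O[C@@H]1CCC2=C(OCc3ccc(OC)cc3)C(=O)C(=C(C)C)C[C@]2(C)[C@H]1C | intermediate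
31 | (3R,4R,5R)-9-hydroxy-8-oxoeremophila-7(11),9-dien-3-yl (2Z)-2-methyl-4-{[(2Z)-2-methylbut-2-enoyl]oxy}but-2-enoate | C/C=C(/C)C(=O)OC/C=C(/C)C(=O)O[C@@H]1CCC2=C(O)C(=O)C(=C(C)C)C[C@]2(C)[C@H]1C | target

**Step count and risks**

Total step count: 19. Longest linear sequence: 14 steps (steps 1–11, 14, 18, 19).

Steps most likely to fail:

1. Step 18. What may go wrong: cathodic loss of iodine from 23 (protodeiodination) or dimerisation of the radical may outrun radical capture at nickel; low-valent nickel may insert into the allylic C4'–O bond of the product; the Z geometry may erode at the alkenylnickel stage. The fallback sets out from 23 and returns at 30. Angelic acid 24 would be O-alkylated with tributyl(iodomethyl)stannane (Cs2CO3, DMF, rt) to give (tributylstannyl)methyl (2Z)-2-methylbut-2-enoate F1. Iodide 23 would then be joined to F1 by a Stille coupling (Pd2(dba)3, AsPh3, CuI, NMP, 50 °C). This forms the same bond by a two-electron transmetalation of an α-oxygenated methylstannane, with no reducing medium and no radical, and would give 30.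

2. Step 8. What may go wrong: the alkoxide may attack the hindered C9 slowly, so that enolisation at C7 and Favorskii-type ring contraction of the epoxy ketone take over. The fallback sets out from 10 and returns at 12. Epoxy ketone 10 would be isomerised by acid (H2SO4 cat., AcOH, rt; then brief K2CO3/MeOH to cleave any C3 acetate), the classical epoxy ketone to diosphenol isomerisation, which also removes the silyl group and would give (4aR,5R,6R)-1,6-dihydroxy-4a,5-dimethyl-4,4a,5,6,7,8-hexahydronaphthalen-2(3H)-one F2. Selective O-alkylation of the acidic enol (PMBCl, K2CO3, DMF) would give the PMB enol ether with free C3–OH F3. Silylation (TBSCl, imidazole, DMF) would then return to 12.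

3. Step 14. What may go wrong: acylation of the hindered alcohol may be slow, so that the activated acid rearranges to the N-acylurea; the nucleophilic catalyst may add to C3' and eliminate, which scrambles the Z geometry or displaces iodide. The fallback sets out from 17 and returns at 23. Alcohol 17 would be oxidised (Dess–Martin periodinane, CH2Cl2) to the (4R,5R)-3-ketone F4. Reduction with L-Selectride (THF, −78 °C) should come from the α face, because the syn-axial C5 methyl blocks axial attack and the C8 carbonyl is flanked by two fully substituted carbons, and give the axial (3S,4R,5R)-3β-alcohol F5. Mitsunobu esterification of F5 with acid 22 (PPh3, DIAD, toluene, 0 °C) uses the acid as nucleophile without acyl activation and inverts C3 to the required 3α ester 23.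

**Further compounds**

F1 | step 18 | (tributylstannyl)methyl (2Z)-2-methylbut-2-enoate | C/C=C(/C)C(=O)OC[Sn](CCCC)(CCCC)CCCC
F2 | step 8 | (4aR,5R,6R)-1,6-dihydroxy-4a,5-dimethyl-4,4a,5,6,7,8-hexahydronaphthalen-2(3H)-one | O[C@@H]1CCC2=C(O)C(=O)CC[C@]2(C)[C@H]1C
F3 | step 8 | (4aR,5R,6R)-6-hydroxy-1-[(4-methoxybenzyl)oxy]-4a,5-dimethyl-4,4a,5,6,7,8-hexahydronaphthalen-2(3H)-one | O[C@@H]1CCC2=C(OCc3ccc(OC)cc3)C(=O)CC[C@]2(C)[C@H]1C
F4 | step 14 | (4R,5R)-9-[(4-methoxybenzyl)oxy]eremophila-7(11),9-diene-3,8-dione | O=C1CCC2=C(OCc3ccc(OC)cc3)C(=O)C(=C(C)C)C[C@]2(C)[C@H]1C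
F5 | step 14 | (3S,4R,5R)-3β-hydroxy-9-[(4-methoxybenzyl)oxy]eremophila-7(11),9-dien-8-one | O[C@H]1CCC2=C(OCc3ccc(OC)cc3)C(=O)C(=C(C)C)C[C@]2(C)[C@H]1C
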